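Abbreviations: MOM = methoxymethyl, TES = triethylsilyl, TMS = trimethylsilyl. Ring positions C2–C8a are flavone (4H-chromen-4-one) locants unless a diene or pyranone is discussed by its own locants.

Numbering key (full list after the steps): 1 (R)-limonene; 3 keto aldehyde; 7 chain iodide; 9 chain acid; 10 1,1-dimethoxyethene; 12 acyl ketene acetal; 14 siloxydiene; 15 methyl 2,4-dihydroxybenzoate; 16 its bis-MOM ether; 17 methyl phenyl sulfoxide; 20 sulfinyl enaminone; 23 sulfinylpyranone; 27 protected flavone; 28 target.

## Analysis of the target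

Compound 28 is a flavone: ring A is fused to pyranone ring C, and ring B is a 2,4-dihydroxyphenyl group on C2. Ring A is substituted everywhere except C6, with methoxy on C5, hydroxyl on C7 and a 5-hydroxy-5-methyl-2-isopropenylhexyl chain on C8. The only stereocentre is C2 of that chain, (R), which carries the isopropenyl group, the benzylic CH2 and the CH2CH2C(CH3)2OH arm. It is isolated and not epimerisable, so a chiral-pool source can fix it once. The sensitive groups are the isopropenyl alkene (acid turns it into a tertiary cation that the 7-hydroxyl or the tertiary alcohol can trap as a cyclic ether), the tertiary alcohol, the free phenols and the pyranone, which opens when nucleophiles add at C2. Two things make the synthesis hard. The methyl sits on the chelated O5 while the more reactive O7 is free, the reverse of what alkylating a 5,7-diol gives. The C8 chain is joined through a saturated CH2, so neither Claisen rearrangement nor allylic C-alkylation of a phloroglucinol can install it. The strategy rests on two features of ring A: C5 (OMe), C6 (H) and C7 (OH) map onto the ketene acetal carbon, the central CH and the silyl enol ether carbon of a 1,1-dimethoxy-3-siloxydiene whose terminus C8 carries the chain, and the C4a–C8a bond is the C3=C2 alkene of a 6-aryl-4-pyranone that already holds ring C and ring B. The aldehyde carbon of ring-opened 1 becomes C8 and C4 of 1 becomes the stereocentre.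

## Retrosynthetic reasoning

28 to 27. Only protecting groups are removed: the two MOM acetals on ring B and the TES ether on the tertiary alcohol. The ring B phenols must be masked through the enolate chemistry and the cycloaddition, and the tertiary alcohol through the organolithium and acid chloride stages. One acid treatment frees all three, and O7 is already free in 27.

27 to 14 and 23. The cuts are C8–C8a and C4a–C5. This is the one cut of ring A that leaves C4, ring C and ring B together in 23 and puts both ring A oxygens on a single diene at different levels, so O5 emerges methylated and O7 free without any selective alkylation. The forward reaction has to join the chain-bearing diene terminus to the oxygen-bearing pyranone carbon and then aromatise by loss of the sulfinyl group and one methoxy group.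

14 to 12, and 12 to 9 and 10. Diene 14 is the silyl enol ether of ketone 12. Ketone 12 is cut between its carbonyl carbon (future C7) and the ketene acetal CH (future C6), giving acid 9 (as chloride 11) and ketene acetal 10. The carbonyl is the natural electrophile and 10 the natural nucleophile. The other cut, alkylating a methyl ketone enolate, would need a chain iodide one carbon shorter than ring-opened 1 supplies.

9 to 7. The carboxyl carbon is removed, leaving iodide 7. Ring-opened 1 ends at the carbon that becomes C8, so exactly one carbon (future C7) must be added, and carboxylation of organolithium 8 does this in one operation.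

7 back to 3. These are functional group changes: silyl ether from tertiary alcohol (6), iodide from primary alcohol (5), tertiary alcohol from the methyl ketone by adding a methyl nucleophile (4), primary alcohol from the aldehyde (3). The aldehyde is reduced before the methyl nucleophile is added, so the two carbonyl groups of 3 are told apart by a single chemoselective reduction.

3 to 1. Reconnecting the aldehyde and ketone carbons of 3 gives the ring alkene of 1. Ozonolysis of that alkene delivers the stereocentre, both arms and the future C8 from an inexpensive terpene.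

23 to 20 and 16. In pyranone locants the cuts are C5–C6 and O1–C2. Enaminone 20 supplies C2, C3 (with sulfur), C4 and C5; ester 16 supplies C6, O1 and ring B. Because the sulfur-bearing carbon is already flanked by the aminomethylene carbon before any 1,3-diketone exists, the ring can close only one way. Making the diketone first would direct aminomethylenation to its central methylene.

20 to 19 to 17, and 16 to 15. Enaminone 20 comes from keto sulfoxide 19 by aminomethylenation, and 19 from sulfoxide 17 by C-acetylation. Ester 16 is the bis-MOM ether of 15.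

## Alternatives that were turned down

Alternative 1: Danheiser benzannulation of ring A. The disconnection removes C8–C8a, C6–C7 and C4a–C8a. That leaves siloxyalkyne A1, whose alkyne carbons are C8 and C7, and 3-methoxycyclobutenone A2. On heating, A2 opens to a vinylketene, adds to A1, and the resulting cyclobutenone opens and recloses by six-electron electrocyclisation to phenol A3 (free hydroxyl on C8a, silyl ether on O7, methoxy on C5, chain on C8). In its favour, every elementary step has close precedent, the polarity of the ynol ether fixes the regiochemistry, and the conditions are neutral. The chain fragment is also shorter, since A1 comes from the aldehyde carbon of 3 at the ester level without an added carbon. On precedent and fragment length it is stronger than the chosen route. Against it, A3 is only ring A. C4 must then be placed on C4a by acylating an electron-rich phenol that has a second, more activated free position at C6, in the presence of the acid-sensitive chain. Condensation with a ring B ester and cyclodehydration follow, four to five further steps on the most valuable material. The chosen strategy instead closes ring A on a pyranone that already carries C4, ring C and ring B, so no substitution on ring A is needed and two steps remain after the annulation.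

Alternative 2: carbonylative three-component annulation of ring C. The cuts are C4a–C4, C4–C3 and O1–C2, giving ortho-iodophenol A4, arylacetylene A5 and a carbonyl carbon supplied under carbonylative cross-coupling conditions. The coupling gives an ynone and the phenol oxygen closes ring C to flavone A6. This is the best-precedented flavone assembly of the four, it is convergent, and it tolerates the free tertiary alcohol and the isopropenyl group. On reliability of its key step it is stronger than the chosen route. Against it, all the difficulty moves into A4: the chain must be attached at C8 through a saturated CH2, for which the fragments from 1 have the wrong carbon count, and iodine must go to C4a and not to the equally activated C6. The iodide is flanked by OH and OMe, which slows oxidative addition, and five-membered closure to an aurone competes. The chosen strategy supplies what this one leaves open, a source for ring A with this pattern.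

Alternative 3: ring A folded on to a preformed pyranone. The cuts are C7–C8 and C5–C6, giving pyranone ester A7 with the ester on C4a and the chain CH2 (C8) on C8a. An excess of lithium amide base removes the vinylogously acidic C8 proton, the carbanion is C-acetylated, and the new methyl ketone enolate closes on the ester to give 5,7-diol A8. In its favour, it needs only anionic chemistry, no labile diene and no sulfur, and iodide 7 could serve as the chain source three steps earlier than in the chosen route. On simplicity of reagents and fragment length it is stronger. Against it, A8 has both O5 and O7 free, so O7 must be protected, the chelated O5 methylated and O7 released, three extra steps. Acetylation must also occur on carbon at a branched secondary carbanion in competition with O-acylation and with attack on the pyranone, and the step is itself without precedent. Novelty risk is comparable; the chosen strategy differentiates O5 and O7 in the bond-forming event and forms both ring bonds in one operation.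

Key step: step 13

Assumption: sulfoxide 17 is used as the racemate, so sulfur-centred stereochemistry in 18–25 is left unspecified (sulfur leaves in step 13); 14 and 20 are drawn without alkene geometry and the transient centres of 2, 24 and 25 are not specified.

## Route

Step 1
Reactants: 1 (R)-(+)-limonene
Product: 3 (3R)-6-oxo-3-(prop-1-en-2-yl)heptanal, via limonene ring ozonide 2 (not isolated)
Conditions: O3 (1.0 equiv), CH2Cl2, −78 °C; then PPh3, −78 °C → rt
Reagents that add atoms: ozone, O=[O+][O-]
Why: Ozonolysis with reductive work-up; the trisubstituted ring alkene is more electron-rich than the 1,1-disubstituted isopropenyl group and should be cleaved first when ozone is limiting, and the stereocentre is not touched.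

Step 2
Reactants: 3 (3R)-6-oxo-3-(prop-1-en-2-yl)heptanal
Product: 4 (5R)-7-hydroxy-5-(prop-1-en-2-yl)heptan-2-one
Conditions: NaBH(OAc)3, THF, rt
Reagents that add atoms: none
Why: Chemoselective hydride reduction; the acetoxy-attenuated borohydride reduces the aldehyde and should leave the methyl ketone.

Step 3
Reactants: 4 (5R)-7-hydroxy-5-(prop-1-en-2-yl)heptan-2-one
Product: 5 (3R)-6-methyl-3-(prop-1-en-2-yl)heptane-1,6-diol
Conditions: MeMgBr (3 equiv), THF, −78 → 0 °C; aq. NH4Cl
Reagents that add atoms: methylmagnesium bromide, C[Mg]Br
Why: Grignard addition; one equivalent is consumed by the hydroxyl, the next adds to the ketone to give the tertiary alcohol, and no stereocentre is formed.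

Step 4
Reactants: 5 (3R)-6-methyl-3-(prop-1-en-2-yl)heptane-1,6-diol
Product: 6 (5R)-7-iodo-2-methyl-5-(prop-1-en-2-yl)heptan-2-ol
Conditions: PPh3, I2, imidazole, CH2Cl2, 0 °C
Reagents that add atoms: iodine, [I][I]
Why: Appel-type iodination; only the primary alcohol forms the alkoxyphosphonium ion, the tertiary alcohol being too hindered.

Step 5
Reactants: 6 (5R)-7-iodo-2-methyl-5-(prop-1-en-2-yl)heptan-2-ol
Product: 7 triethyl{[(5R)-7-iodo-2-methyl-5-(prop-1-en-2-yl)heptan-2-yl]oxy}silane
Conditions: Et3SiOTf, 2,6-lutidine, CH2Cl2, −78 → 0 °C
Reagents that add atoms: triethylsilyl trifluoromethanesulfonate, CC[Si](CC)(CC)OS(=O)(=O)C(F)(F)F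
Why: Silylation of a hindered tertiary alcohol with a silyl triflate and a hindered base; the primary iodide is inert.

Step 6
Reactants: 7 triethyl{[(5R)-7-iodo-2-methyl-5-(prop-1-en-2-yl)heptan-2-yl]oxy}silane
Product: 9 (4R)-7-methyl-4-(prop-1-en-2-yl)-7-(triethylsilyloxy)octanoic acid, via chain alkyllithium 8 (not isolated)
Conditions: t-BuLi (2.1 equiv), Et2O–pentane, −78 °C; CO2, −78 °C → rt; aq. HCl to pH 4, 0 °C
Reagents that add atoms: carbon dioxide, O=C=O
Why: Iodine–lithium exchange and carboxylation add the carbon that becomes C7, the former aldehyde carbon becoming the α-carbon (future C8); a 4-pentenyllithium should not cyclise at −78 °C.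

Step 7
Reactants: 9 (4R)-7-methyl-4-(prop-1-en-2-yl)-7-(triethylsilyloxy)octanoic acid; 10 1,1-dimethoxyethene
Product: 12 (6R)-1,1-dimethoxy-9-methyl-6-(prop-1-en-2-yl)-9-(triethylsilyloxy)dec-1-en-3-one, via chain acid chloride 11 (not isolated)
Conditions: Me2C=C(Cl)NMe2, CH2Cl2, 0 °C → rt; then 10 (3 equiv), Et2O, 0 °C → rt
Reagents that add atoms: none
Why: The α-chloroenamine forms the acid chloride without free acid, and C-acylation of the ketene acetal at its nucleophilic CH2 carbon is the classical route to β,β-dialkoxy enones; a second equivalent of 10 takes up the HCl, so the silyl ether and the alkene should not meet acid.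

Step 8
Reactants: 12 (6R)-1,1-dimethoxy-9-methyl-6-(prop-1-en-2-yl)-9-(triethylsilyloxy)dec-1-en-3-one
Product: 14 (6R)-1,1-dimethoxy-9-methyl-6-(prop-1-en-2-yl)-9-(triethylsilyloxy)-3-(trimethylsilyloxy)deca-1,3-diene, via lithium enolate 13 (not isolated)
Conditions: LiN(i-Pr)2, THF, −78 °C; Me3SiCl, −78 → 0 °C; pentane, filtration, no aqueous work-up
Reagents that add atoms: chlorotrimethylsilane, C[Si](C)(C)Cl
Why: Kinetic deprotonation at the only enolisable methylene and O-silylation; as with other ketones bearing an sp2 group on the carbonyl, mainly the (3Z) silyl enol ether is expected, which places the chain outward in the s-cis diene.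

Step 9
Reactants: 15 methyl 2,4-dihydroxybenzoate
Product: 16 methyl 2,4-bis(methoxymethoxy)benzoate
Conditions: NaH, MeOCH2Cl, DMF, 0 °C → rt
Reagents that add atoms: chloromethyl methyl ether, COCCl
Why: Williamson-type O-alkylation of both phenoxides; full deprotonation with NaH overcomes the hydrogen bond of the 2-hydroxyl to the ester.

Step 10
Reactants: 17 methyl phenyl sulfoxide (2 equiv)
Product: 19 1-(phenylsulfinyl)propan-2-one, via lithiated sulfoxide 18 (not isolated)
Conditions: LiN(i-Pr)2 (2 equiv), THF, −78 °C; EtOAc (1 equiv), −78 → 0 °C; aq. NH4Cl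
Reagents that add atoms: ethyl acetate, CCOC(C)=O
Why: Claisen-type acylation of an α-sulfinyl carbanion by an ester, the standard route to β-keto sulfoxides; two equivalents of carbanion are used because the product is deprotonated as it forms.

Step 11
Reactants: 19 1-(phenylsulfinyl)propan-2-one
Product: 20 4-(dimethylamino)-3-(phenylsulfinyl)but-3-en-2-one
Conditions: Me2NCH(OMe)2, toluene, 60 °C
Reagents that add atoms: N,N-dimethylformamide dimethyl acetal, COC(OC)N(C)C
Why: Aminomethylenation of the active methylene between sulfinyl and carbonyl; the methyl group is far less acidic and stays free, which fixes the sulfur-bearing carbon as the future C4a.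

Step 12
Reactants: 20 4-(dimethylamino)-3-(phenylsulfinyl)but-3-en-2-one; 16 methyl 2,4-bis(methoxymethoxy)benzoate
Product: 23 6-[2,4-bis(methoxymethoxy)phenyl]-3-(phenylsulfinyl)-4H-pyran-4-one, via enaminone lithium enolate 21 (not isolated), via acyclic diketone enaminone 22 (not isolated)
Conditions: LiN(i-Pr)2 (2.2 equiv), THF, −78 °C; 16, −78 °C → rt; then AcOH, 50 °C
Reagents that add atoms: none
Why: Crossed Claisen condensation of the methyl-side enolate of the enaminone with a non-enolisable ester, then acid-induced addition of the aroyl enol oxygen to the aminomethylene carbon with loss of dimethylamine; this acylation–cyclisation of β-amino and β-alkoxy enones is an established route to 2-substituted 4-pyranones.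

Step 13
Reactants: 14 (6R)-1,1-dimethoxy-9-methyl-6-(prop-1-en-2-yl)-9-(triethylsilyloxy)-3-(trimethylsilyloxy)deca-1,3-diene (2.5 equiv); 23 6-[2,4-bis(methoxymethoxy)phenyl]-3-(phenylsulfinyl)-4H-pyran-4-one
Product: 27 2-[2,4-bis(methoxymethoxy)phenyl]-7-hydroxy-5-methoxy-8-[(2R)-5-methyl-2-(prop-1-en-2-yl)-5-(triethylsilyloxy)hexyl]-4H-chromen-4-one, via sulfinyl cycloadduct 24 (not isolated), via ketal dienone 25 (not isolated), via 7-O-trimethylsilyl flavone 26 (not isolated)
Conditions: toluene, 0 → 70 °C; then K2CO3 (cat.), MeOH, 0 °C → rt
Reagents that add atoms: none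
Why: Proposed new method: diene 14 should add across the sulfinyl-bearing C2=C3 alkene of 23 in a Diels–Alder reaction of normal electron demand, or in its stepwise form (vinylogous Mukaiyama–Michael addition, then 6-(enolexo)-exo-trig closure of the α-sulfinyl enol carbon on the dimethoxycarbenium ion), to give cis-fused adduct 24 with the new bonds C8–C8a and C4a–C5; the closest known reactions are additions of 1,1-dialkoxy-3-siloxydienes to halo- and sulfinylquinones with aromatisation by elimination, and of siloxydienes to chromones that carry an acceptor on C3. Ring A is closed by this [4+2] cycloaddition. The α-keto sulfoxide on C4a should then undergo thermal syn elimination with the cis hydrogen on C8a (24 to 25), restoring the C4a=C8a alkene, after which K2CO3 in MeOH expels one methoxy group of the C5 ketal by way of the C8 carbanion (25 to 26) and cleaves the aryl TMS ether to free O7 (26 to 27). The centres created at C4a, C8 and C8a are all destroyed on aromatisation and the chain stereocentre is remote and not enolisable, so no stereocontrol is required. The step needs regioselectivity that places the chain-bearing terminus on C8a; this follows from pairing the most nucleophilic diene carbon (C4 of 14, future C8) with the pyranone carbon that is β to both C=O and S=O (C2 of 23), which leaves the ketene acetal carbon to join the sulfinyl carbon. It also needs site selectivity between the two pyranone alkenes, which the sulfinyl group secures by activating only C2=C3 while the aryl-bearing C5=C6 alkene stays unactivated and more hindered. No Lewis acid is used, so that opening of the pyranone after conjugate addition is not promoted, and the excess of 14 also serves to take up the sulfenic acid.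

Step 14
Reactants: 27 2-[2,4-bis(methoxymethoxy)phenyl]-7-hydroxy-5-methoxy-8-[(2R)-5-methyl-2-(prop-1-en-2-yl)-5-(triethylsilyloxy)hexyl]-4H-chromen-4-one
Product: 28 2-(2,4-dihydroxyphenyl)-7-hydroxy-8-[(2R)-5-hydroxy-5-methyl-2-(prop-1-en-2-yl)hexyl]-5-methoxy-4H-chromen-4-one
Conditions: HCl (2 M aq.), MeOH–THF, rt
Reagents that add atoms: none
Why: Acid-catalysed acetal solvolysis of both MOM ethers and protodesilylation of the TES ether; at room temperature in dilute acid, oxocarbenium formation from the acetals should be much faster than protonation of the 1,1-disubstituted alkene.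

## Compound list

1 | (R)-(+)-limonene, (4R)-1-methyl-4-(prop-1-en-2-yl)cyclohex-1-ene | C=C(C)[C@@H]1CCC(C)=CC1 | starting material
2 | 1-methyl-4-(prop-1-en-2-yl)-7,8,9-trioxabicyclo[4.2.1]nonane, secondary ozonide of the ring alkene, C4 as in 1, acetal carbons unspecified (not isolated) | C=C(C)[C@@H]1CCC2(C)OOC(C1)O2 | intermediate
3 | (3R)-6-oxo-3-(prop-1-en-2-yl)heptanal | C=C(C)[C@H](CCC(C)=O)CC=O | intermediate
4 | (5R)-7-hydroxy-5-(prop-1-en-2-yl)heptan-2-one | C=C(C)[C@H](CCC(C)=O)CCO | intermediate
5 | (3R)-6-methyl-3-(prop-1-en-2-yl)heptane-1,6-diol | C=C(C)[C@H](CCC(C)(C)O)CCO | intermediate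
6 | (5R)-7-iodo-2-methyl-5-(prop-1-en-2-yl)heptan-2-ol | C=C(C)[C@H](CCC(C)(C)O)CCI | intermediate
7 | triethyl{[(5R)-7-iodo-2-methyl-5-(prop-1-en-2-yl)heptan-2-yl]oxy}silane | C=C(C)[C@H](CCC(C)(C)O[Si](CC)(CC)CC)CCI | intermediate
8 | [6-methyl-3-(prop-1-en-2-yl)-6-(triethylsilyloxy)heptyl]lithium, spatial arrangement as in 7 (descriptor 3S because lithium ranks below carbon) (not isolated) | C=C(C)[C@H](CCC(C)(C)O[Si](CC)(CC)CC)CC[Li] | intermediate
9 | (4R)-7-methyl-4-(prop-1-en-2-yl)-7-(triethylsilyloxy)octanoic acid | C=C(C)[C@H](CCC(C)(C)O[Si](CC)(CC)CC)CCC(=O)O | intermediate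
10 | 1,1-dimethoxyethene | C=C(OC)OC | starting material
11 | (4R)-7-methyl-4-(prop-1-en-2-yl)-7-(triethylsilyloxy)octanoyl chloride (not isolated) | C=C(C)[C@H](CCC(C)(C)O[Si](CC)(CC)CC)CCC(=O)Cl | intermediate
12 | (6R)-1,1-dimethoxy-9-methyl-6-(prop-1-en-2-yl)-9-(triethylsilyloxy)dec-1-en-3-one | C=C(C)[C@H](CCC(C)(C)O[Si](CC)(CC)CC)CCC(=O)C=C(OC)OC | intermediate
13 | lithium (6R)-1,1-dimethoxy-9-methyl-6-(prop-1-en-2-yl)-9-(triethylsilyloxy)deca-1,3-dien-3-olate (not isolated) | C=C(C)[C@H](CCC(C)(C)O[Si](CC)(CC)CC)CC=C(O[Li])C=C(OC)OC | intermediate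
14 | (6R)-1,1-dimethoxy-9-methyl-6-(prop-1-en-2-yl)-9-(triethylsilyloxy)-3-(trimethylsilyloxy)deca-1,3-diene, C3=C4 geometry not fixed, 3Z expected to predominate | C=C(C)[C@H](CCC(C)(C)O[Si](CC)(CC)CC)CC=C(O[Si](C)(C)C)C=C(OC)OC | intermediate
15 | methyl 2,4-dihydroxybenzoate | COC(=O)c1ccc(O)cc1O | starting material
16 | methyl 2,4-bis(methoxymethoxy)benzoate | COCOc1ccc(C(=O)OC)c(OCOC)c1 | intermediate
17 | methyl phenyl sulfoxide (racemic) | CS(=O)c1ccccc1 | starting material
18 | [(phenylsulfinyl)methyl]lithium (not isolated) | [Li]CS(=O)c1ccccc1 | intermediate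
19 | 1-(phenylsulfinyl)propan-2-one | CC(=O)CS(=O)c1ccccc1 | intermediate
20 | 4-(dimethylamino)-3-(phenylsulfinyl)but-3-en-2-one | CC(=O)C(=CN(C)C)S(=O)c1ccccc1 | intermediate
21 | lithium 4-(dimethylamino)-3-(phenylsulfinyl)buta-1,3-dien-2-olate (not isolated) | C=C(O[Li])C(=CN(C)C)S(=O)c1ccccc1 | intermediate
22 | 1-[2,4-bis(methoxymethoxy)phenyl]-5-(dimethylamino)-4-(phenylsulfinyl)pent-4-ene-1,3-dione (not isolated) | CN(C)C=C(C(=O)CC(=O)c1ccc(OCOC)cc1OCOC)S(=O)c1ccccc1 | intermediate
23 | 6-[2,4-bis(methoxymethoxy)phenyl]-3-(phenylsulfinyl)-4H-pyran-4-one | O=c1cc(-c2ccc(OCOC)cc2OCOC)occ1S(=O)c1ccccc1 | intermediate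
24 | 2-[2,4-bis(methoxymethoxy)phenyl]-5,5-dimethoxy-8-[(2R)-5-methyl-2-(prop-1-en-2-yl)-5-(triethylsilyloxy)hexyl]-4a-(phenylsulfinyl)-7-(trimethylsilyloxy)-4a,5,8,8a-tetrahydro-4H-chromen-4-one, ring centres unspecified (not isolated) | C=C(C)[C@H](CCC(C)(C)O[Si](CC)(CC)CC)CC1C(O[Si](C)(C)C)=CC(OC)(OC)C2(S(=O)c3ccccc3)C(=O)C=C(c3ccc(OCOC)cc3OCOC)OC12 | intermediate
25 | 2-[2,4-bis(methoxymethoxy)phenyl]-5,5-dimethoxy-8-[(2R)-5-methyl-2-(prop-1-en-2-yl)-5-(triethylsilyloxy)hexyl]-7-(trimethylsilyloxy)-5,8-dihydro-4H-chromen-4-one, C8 unspecified (not isolated) | C=C(C)[C@H](CCC(C)(C)O[Si](CC)(CC)CC)CC1C(O[Si](C)(C)C)=CC(OC)(OC)C2=C1OC(c1ccc(OCOC)cc1OCOC)=CC2=O | intermediate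
26 | 2-[2,4-bis(methoxymethoxy)phenyl]-5-methoxy-8-[(2R)-5-methyl-2-(prop-1-en-2-yl)-5-(triethylsilyloxy)hexyl]-7-(trimethylsilyloxy)-4H-chromen-4-one (not isolated) | C=C(C)[C@H](CCC(C)(C)O[Si](CC)(CC)CC)Cc1c(O[Si](C)(C)C)cc(OC)c2c(=O)cc(-c3ccc(OCOC)cc3OCOC)oc12 | intermediate
27 | 2-[2,4-bis(methoxymethoxy)phenyl]-7-hydroxy-5-methoxy-8-[(2R)-5-methyl-2-(prop-1-en-2-yl)-5-(triethylsilyloxy)hexyl]-4H-chromen-4-one | C=C(C)[C@H](CCC(C)(C)O[Si](CC)(CC)CC)Cc1c(O)cc(OC)c2c(=O)cc(-c3ccc(OCOC)cc3OCOC)oc12 | intermediate
28 | 2-(2,4-dihydroxyphenyl)-7-hydroxy-8-[(2R)-5-hydroxy-5-methyl-2-(prop-1-en-2-yl)hexyl]-5-methoxy-4H-chromen-4-one | C=C(C)[C@H](CCC(C)(C)O)Cc1c(O)cc(OC)c2c(=O)cc(-c3ccc(O)cc3O)oc12 | target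

## Step count and least certain steps

Total step count: 14 (steps 1–8 to diene 14, steps 9–12 to pyranone 23, then steps 13 and 14). Longest linear sequence: 10 steps (steps 1–8, 13 and 14).

Step 13 (key step, proposed new method). The pyranone alkene is donor-substituted by the ring oxygen and may be too weak a dienophile, so that hydrolysis or desilylation of 14 outruns cycloaddition. Attack through the ketene acetal α-carbon of 14 would give open-chain adducts that cannot close. Conjugate addition may be followed by opening of the pyranone at O1–C8a, and the sulfenic acid released may add to the isopropenyl group. The fallback uses known reaction types, sets out from acid 9 and pyranone 23, and comes back at 28. Acid 9 is homologated with 1,1′-carbonyldiimidazole and Mg(O2CCH2CO2Me)2 to the β-keto ester methyl (6R)-9-methyl-3-oxo-6-(prop-1-en-2-yl)-9-(triethylsilyloxy)decanoate F1. Its dianion (NaH, then n-BuLi, THF) should add through the γ-carbon to C2 of 23 at −78 °C, and warming in toluene should expel the sulfenic acid, the addition–elimination sequence known for 3-sulfinylchromones, to give the 2-substituted pyranone keto ester F2. Cs2CO3 in DMF should close ring A by intramolecular Claisen condensation of the pyranone carbon (future C4a) on the ester, a cyclisation known from polyketide model work, to give the 5,7-dihydroxy analogue of 27, F3 (the same structure as A8). The unchelated O7 is protected selectively (MeOCH2Cl, i-Pr2NEt) to give the 7-O-MOM ether F4. The chelated O5 is then methylated (MeI, K2CO3, DMF, 50 °C) to give the 5-O-methyl 7-O-MOM flavone F5. The conditions of step 14 remove three MOM ethers and the TES ether to give 28.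

Step 8. Diene 14 may lose silicon or hydrolyse during isolation, silylation may occur partly on carbon, and the minor alkene isomer would be a poor cycloaddition partner. The fallback sets out from 12 and 23 and comes back at 27. Lithium enolate 13 is not silylated but added directly to 23 at −78 °C → rt in a sequential double Michael addition (an anionic formal [4+2] of a kinetic enone enolate). Warming then brings about sulfoxide elimination and loss of methoxide, and work-up protonates the C7 phenoxide to give 27. No new isolated compound arises (entry F0).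

Step 12. The electron-rich ester 16 may react slowly with enolate 21, the sulfinyl group may undergo side reactions under strong base (attack at sulfur) or during the acid cyclisation (Pummerer-type change), and dimethylamine loss may stall. A more reactive acyl donor such as the acyl imidazolide addresses only the first point. The fallback sets out from 16 and comes back at 23, carrying sulfur at the sulfide level. Commercial 1-(phenylsulfanyl)propan-2-one F6 is aminomethylenated with Me2NCH(OMe)2 to 4-(dimethylamino)-3-(phenylsulfanyl)but-3-en-2-one F7. Acylation with 16 and cyclisation as in step 12 give 6-[2,4-bis(methoxymethoxy)phenyl]-3-(phenylsulfanyl)-4H-pyran-4-one F8. One equivalent of m-chloroperbenzoic acid in CH2Cl2 at −78 °C oxidises the sulfide to sulfoxide 23.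

Step 14. Acid may protonate the isopropenyl group, after which the 7-hydroxyl or the tertiary alcohol would close a cyclic ether, or the tertiary alcohol may ionise and eliminate before the last MOM ether is gone. The fallback changes the protecting groups, sets out from 15 and comes back at 28. Phenol 15 is allylated (allyl bromide, K2CO3, DMF) to methyl 2,4-bis(prop-2-en-1-yloxy)benzoate F9. Steps 12 and 13 with F9 in place of 16 give the bis(allyloxy) sulfinylpyranone F10 and the bis(allyloxy) analogue of 27, F11. Pd(PPh3)4 (zerovalent palladium) with morpholine in THF transfers both allyl groups to the amine and gives the TES ether of 28, F12. HF·pyridine buffered with pyridine in THF removes the silyl group to give 28, so the free 7-hydroxyl and the isopropenyl group never meet protic acid.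

## Further compounds

F1 | step 13 | methyl (6R)-9-methyl-3-oxo-6-(prop-1-en-2-yl)-9-(triethylsilyloxy)decanoate | C=C(C)[C@H](CCC(C)(C)O[Si](CC)(CC)CC)CCC(=O)CC(=O)OC
F2 | step 13 | methyl (6R)-4-{6-[2,4-bis(methoxymethoxy)phenyl]-4-oxo-4H-pyran-2-yl}-9-methyl-3-oxo-6-(prop-1-en-2-yl)-9-(triethylsilyloxy)decanoate, C4 unspecified | C=C(C)[C@H](CCC(C)(C)O[Si](CC)(CC)CC)CC(C(=O)CC(=O)OC)c1cc(=O)cc(-c2ccc(OCOC)cc2OCOC)o1
F3 | step 13 | 2-[2,4-bis(methoxymethoxy)phenyl]-5,7-dihydroxy-8-[(2R)-5-methyl-2-(prop-1-en-2-yl)-5-(triethylsilyloxy)hexyl]-4H-chromen-4-one | C=C(C)[C@H](CCC(C)(C)O[Si](CC)(CC)CC)Cc1c(O)cc(O)c2c(=O)cc(-c3ccc(OCOC)cc3OCOC)oc12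
F4 | step 13 | 2-[2,4-bis(methoxymethoxy)phenyl]-5-hydroxy-7-(methoxymethoxy)-8-[(2R)-5-methyl-2-(prop-1-en-2-yl)-5-(triethylsilyloxy)hexyl]-4H-chromen-4-one | C=C(C)[C@H](CCC(C)(C)O[Si](CC)(CC)CC)Cc1c(OCOC)cc(O)c2c(=O)cc(-c3ccc(OCOC)cc3OCOC)oc12
F5 | step 13 | 2-[2,4-bis(methoxymethoxy)phenyl]-5-methoxy-7-(methoxymethoxy)-8-[(2R)-5-methyl-2-(prop-1-en-2-yl)-5-(triethylsilyloxy)hexyl]-4H-chromen-4-one | C=C(C)[C@H](CCC(C)(C)O[Si](CC)(CC)CC)Cc1c(OCOC)cc(OC)c2c(=O)cc(-c3ccc(OCOC)cc3OCOC)oc12
F0 | step 8 | none | none
F6 | step 12 | 1-(phenylsulfanyl)propan-2-one | CC(=O)CSc1ccccc1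
F7 | step 12 | 4-(dimethylamino)-3-(phenylsulfanyl)but-3-en-2-one | CC(=O)C(=CN(C)C)Sc1ccccc1
F8 | step 12 | 6-[2,4-bis(methoxymethoxy)phenyl]-3-(phenylsulfanyl)-4H-pyran-4-one | O=c1cc(-c2ccc(OCOC)cc2OCOC)occ1Sc1ccccc1
F9 | step 14 | methyl 2,4-bis(prop-2-en-1-yloxy)benzoate | C=CCOc1ccc(C(=O)OC)c(OCC=C)c1
F10 | step 14 | 6-[2,4-bis(prop-2-en-1-yloxy)phenyl]-3-(phenylsulfinyl)-4H-pyran-4-one | O=c1cc(-c2ccc(OCC=C)cc2OCC=C)occ1S(=O)c1ccccc1
F11 | step 14 | 2-[2,4-bis(prop-2-en-1-yloxy)phenyl]-7-hydroxy-5-methoxy-8-[(2R)-5-methyl-2-(prop-1-en-2-yl)-5-(triethylsilyloxy)hexyl]-4H-chromen-4-one | C=C(C)[C@H](CCC(C)(C)O[Si](CC)(CC)CC)Cc1c(O)cc(OC)c2c(=O)cc(-c3ccc(OCC=C)cc3OCC=C)oc12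
F12 | step 14 | 2-(2,4-dihydroxyphenyl)-7-hydroxy-5-methoxy-8-[(2R)-5-methyl-2-(prop-1-en-2-yl)-5-(triethylsilyloxy)hexyl]-4H-chromen-4-one | C=C(C)[C@H](CCC(C)(C)O[Si](CC)(CC)CC)Cc1c(O)cc(OC)c2c(=O)cc(-c3ccc(O)cc3O)oc12
A1 | alternative 1 | triethyl{[(5R)-2-methyl-5-(prop-1-en-2-yl)-8-(triisopropylsilyloxy)oct-7-yn-2-yl]oxy}silane | C=C(C)[C@H](CCC(C)(C)O[Si](CC)(CC)CC)CC#CO[Si](C(C)C)(C(C)C)C(C)C
A2 | alternative 1 | 3-methoxycyclobut-2-en-1-one | COC1=CC(=O)C1
A3 | alternative 1 | 5-methoxy-2-[(2R)-5-methyl-2-(prop-1-en-2-yl)-5-(triethylsilyloxy)hexyl]-3-(triisopropylsilyloxy)phenol | C=C(C)[C@H](CCC(C)(C)O[Si](CC)(CC)CC)Cc1c(O)cc(OC)cc1O[Si](C(C)C)(C(C)C)C(C)C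
A4 | alternative 2 | 6-[(2R)-5-hydroxy-5-methyl-2-(prop-1-en-2-yl)hexyl]-2-iodo-3-methoxy-5-(methoxymethoxy)phenol | C=C(C)[C@H](CCC(C)(C)O)Cc1c(OCOC)cc(OC)c(I)c1O
A5 | alternative 2 | 1-ethynyl-2,4-bis(methoxymethoxy)benzene | C#Cc1ccc(OCOC)cc1OCOC
A6 | alternative 2 | 2-[2,4-bis(methoxymethoxy)phenyl]-8-[(2R)-5-hydroxy-5-methyl-2-(prop-1-en-2-yl)hexyl]-5-methoxy-7-(methoxymethoxy)-4H-chromen-4-one | C=C(C)[C@H](CCC(C)(C)O)Cc1c(OCOC)cc(OC)c2c(=O)cc(-c3ccc(OCOC)cc3OCOC)oc12
A7 | alternative 3 | methyl 6-[2,4-bis(methoxymethoxy)phenyl]-2-[(3S)-6-methyl-3-(prop-1-en-2-yl)-6-(triethylsilyloxy)heptyl]-4-oxo-4H-pyran-3-carboxylate (spatial arrangement at the chain centre as in 28) | C=C(C)[C@H](CCC(C)(C)O[Si](CC)(CC)CC)CCc1oc(-c2ccc(OCOC)cc2OCOC)cc(=O)c1C(=O)OC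
A8 | alternative 3 | 2-[2,4-bis(methoxymethoxy)phenyl]-5,7-dihydroxy-8-[(2R)-5-methyl-2-(prop-1-en-2-yl)-5-(triethylsilyloxy)hexyl]-4H-chromen-4-one | C=C(C)[C@H](CCC(C)(C)O[Si](CC)(CC)CC)Cc1c(O)cc(O)c2c(=O)cc(-c3ccc(OCOC)cc3OCOC)oc12
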